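The data were generated by integration with made-up constants; scatter was added.

Comparing two charges at one clock time gives a different factor from comparing them at one conversion when the product curve bends upward, and the question about this flask stands at one conversion.

| flask | substrate | precatalyst | remark |
|---|---|---|---|
| birch | 0.051 M | 0.0067 mol% | run made earlier |
| alder | 0.051 M | 0.015 mol% | run made earlier |
| larch | 0.10 M | 0.01 mol% | run made earlier |
| flask | 0.051 M | 0.01 mol% |  |

| run | time / h | product / % | substrate / % |
|---|---|---|---|
| birch | 1.33 | 0 | 99.5 |
| birch | 4.00 | 0.7 | 100.1 |
| birch | 8.00 | 1.6 | 95.9 |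
| birch | 10.0 | 1.3 | 98.7 |
| birch | 15.0 | 4.6 | 96.4 |
| alder | 1.33 | 0 | 99.1 |
| alder | 4.00 | 2.4 | 99.2 |
| alder | 8.00 | 4.4 | 96.1 |
| alder | 10.0 | 6.5 | 93.1 |
| alder | 15.0 | 11.7 | 87.8 |
| larch | 1.33 | 2.0 | 101.5 |
| larch | 2.50 | 0.6 | 100.5 |
| larch | 4.00 | 0.5 | 101.4 |
| larch | 8.00 | 3.0 | 96.5 |
| larch | 15.0 | 9.0 | 89.6 |

(standard deviation of a reading: 1 percentage point)



* factor on the rate of making product when 5.0 % of the substrate are converted if precatalyst is charged twice over
* factor on the rate when 5.0 % of the substrate are converted if precatalyst is charged at 0.002 mol% instead

Take the main step by itself: catalyst works at a steady amount from the first moment, [product] rises in a straight line, and at one conversion the rate goes with the charge, so doubling gives 2 and the smaller charge 0.200. Add a slow switching-on out of the precatalyst (an induction period): working catalyst grows in step with time, [product] goes as time squared, a smaller charge reaches the mark later, and the rate at the mark goes as the square root of the charge, giving 1.41 and 0.447. Add whatever flattens that growth, and the curve lies between these two pictures.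

So the rule is this: if, at one starting [substrate], [product] rises as charge times time to the power n, the growth exponent, then the rate at one conversion goes as the n-th root of the charge. Between 8.00 h and 15.0 h, readings that straddle 5.0 % in alder and larch, the three runs average 1.66, a rough reading with 1 percentage point of scatter on readings this small. The reckoning here is therefore 1.52 for doubling and 0.380 for the smaller charge.

The forecast stands higher on doubling and lower on the smaller charge, at 2.1 and 0.17, the latter called “an uncertain extrapolation”.

The flask gives 1.51 and 0.334.

    substrate + enzyme → product + enzyme, rate k1*[substrate]*[enzyme]/(1 + ([substrate]/Km1) + ([product]/Kp1)) (36.0 mM, 17.0 mM, k = 50000 M⁻¹ h⁻¹)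
    enzyme → spent catalyst (k = 0.0160 h⁻¹)
    precatalyst ⇌ enzyme (K = 0.290, k = 0.00930 h⁻¹)

At 12.5 h, just past the mark reached at 11.4 h, the flask holds 8.27 % of its catalyst as enzyme, 90.8 % as precatalyst and 0.926 % as spent catalyst. Through the rule, 1.51 means an exponent of 1.69. The flask with the smaller charge, at 0.334, means 1.47. The rule with the exponent 1.66 read from the runs puts the mark of that flask at about 30.2 h, an estimate, and at that conversion 3.95 % of its catalyst is spent catalyst.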